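Assumption: the SMILES is taken literally (cis-fused hydroazulene). Daucane locants are used throughout: C1 = CH3-bearing ring-fusion carbon, C2/C3 = CH2, C4 = C(OH)(iPr), C5 = ring-fusion CH, C6 = CH–O-anisoyl, C7 = CH2, C8 = C(CH3)=, C9 = CH=, C10 = CH–OAc. β is the face of the C1 methyl; the target is (1S,4R,5R,6S,10S) with 1β-CH3, 5β-H, 4β-OH, 6α-O, 10β-O.

**Retrosynthetic overview**
1. 22 ⇐ oxygen-bridged tricycle 18: the anisoyl cation acylates the bridging O6 and acetate opens the allylic C10–O bond with inversion (key C–O bond; both esters in one operation).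
2. 18 ⇐ ketone 14: enol triflate, isopropyl cross-coupling, then Markovnikov hydration (C4–O from the β face).
3. 14 ⇐ diene diol 12: ring-closing metathesis (seven-membered ring), then Re2O7 allylic transposition with capture of C10 by the C6 hydroxyl (makes the bridge, erases C8).
4. 12 ⇐ 3-ethenylcyclopentenone 8 + MeMgBr + aldehyde 5: catalytic asymmetric conjugate addition/aldol (C1, C5, C6).
5. Ring order: cyclopentane (from 6) → cycloheptene → oxygen bridge → bridge opened in the last step.

**Route**

Step 1
Reactants: 1 ethyl acetate; 2 but-3-en-2-one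
Product: 4 ethyl 3-methyl-3-(trimethylsilyloxy)pent-4-enoate (racemic), via lithium alkoxide 3 (not isolated)
Conditions: LiN(iPr)2, THF, −78 °C; then Me3SiCl, −78 °C → rt
Reagents that add atoms: chlorotrimethylsilane C[Si](C)(C)Cl
Why: Kinetic 1,2-addition (aldol type) of the lithium ester enolate to the enone carbonyl, then O-silylation of the tertiary alkoxide; the new carbinol carbon (later C8) is racemic on purpose because it is erased in step 5.

Step 2
Reactants: 4 ethyl 3-methyl-3-(trimethylsilyloxy)pent-4-enoate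
Product: 5 3-methyl-3-(trimethylsilyloxy)pent-4-enal (racemic)
Conditions: iBu2AlH, CH2Cl2, −78 °C; MeOH, aqueous work-up
Reagents that add atoms: none
Why: Low-temperature half-reduction of an ester to the aldehyde through the stable aluminium hemiacetal; the silyl ether prevents retro-aldol cleavage.

Step 3
Reactants: 6 3-ethoxycyclopent-2-en-1-one
Product: 8 3-ethenylcyclopent-2-en-1-one, via magnesium alkoxide 7 (not isolated)
Conditions: CH2=CHMgBr, THF, 0 °C; then 1 M HCl, 0 °C
Reagents that add atoms: vinylmagnesium bromide C=C[Mg]Br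
Why: Stork–Danheiser sequence: 1,2-addition to the vinylogous ester, then acid hydrolysis with carbonyl transposition gives the cross-conjugated dienone.

Step 4
Reactants: 8 3-ethenylcyclopent-2-en-1-one; 5 3-methyl-3-(trimethylsilyloxy)pent-4-enal
Product: 12 (2R,3R)-3-ethenyl-2-[(1S)-1,3-dihydroxy-3-methylpent-4-en-1-yl]-3-methylcyclopentan-1-one (both C3′ epimers), via magnesium enolate 9 (not isolated), via titanium enolate 10 (not isolated), via O-silyl aldol 11 (not isolated)
Conditions: MeMgBr, Cu(OTf)2 (3 mol %), chiral imidazolinium chloride (N-heterocyclic carbene precursor, 4 mol %), Et2O, −10 °C; ClTi(OiPr)3, −78 → −40 °C; 5, −78 °C; citric acid, MeOH, 0 °C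
Reagents that add atoms: methylmagnesium bromide C[Mg]Br
Why: Copper-catalysed asymmetric conjugate addition (1,4-selective on β-alkenyl enones with carbene–copper/Grignard systems) sets C1; the regiodefined enolate, as its titanium triisopropoxide enolate, gives the syn aldol (C6) and is attacked at C5 anti to the C1 methyl, i.e. syn to the flat vinyl group (expected about 90 % ee, about 2:1 at C5, about 4:1 syn:anti, 1:1 at C8, which is irrelevant).

Step 5
Reactants: 12 aldol diol
Product: 14 bridged ether ketone (6α,10α-epoxy, C8=C9, 4-oxo, 1β-CH3, 5β-H), via cycloheptene diol 13 (not isolated)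
Conditions: second-generation Hoveyda–Grubbs catalyst RuCl2(=CH-C6H4-2-OiPr)(SIMes) (10 mol %), toluene (0.005 M), 80 °C, argon sparge; then Re2O7 (5 mol %), CH2Cl2, 0 °C → rt
Reagents that add atoms: none
Why: Hydroxyl-assisted ring-closing metathesis closes the cycloheptene (sterically demanding, both vinyl groups sit on fully substituted carbons); Re2O7-catalysed 1,3-transposition of the tertiary allylic alcohol through the allyl perrhenate then lets the C6 hydroxyl capture C10 on the α face, the only face it can reach, so both C8 epimers converge and only the 5β-H/6α-O diastereomer can bridge (minor aldol isomers stay as diols and are removed).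

Step 6
Reactants: 14 bridged ether ketone
Product: 15 enol triflate of 14 (C3=C4–OTf)
Conditions: KN(SiMe3)2, THF, −78 °C; PhNTf2, −78 → 0 °C
Reagents that add atoms: N-phenylbis(trifluoromethanesulfonimide) O=S(=O)(N(c1ccccc1)S(=O)(=O)C(F)(F)F)C(F)(F)F
Why: Kinetic deprotonation at the C3 methylene rather than the hindered C5 methine, then O-triflation of the enolate; no free hydroxyl is present because O6 is tied up in the bridge.

Step 7
Reactants: 15 enol triflate
Product: 16 4-isopropyl-Δ3 alkene of the bridged ether (C3=C4–iPr, C8=C9, 6α,10α-epoxy)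
Conditions: iPrMgCl, Fe(acac)3 (5 mol %), THF/NMP, −30 °C, 15 min
Reagents that add atoms: isopropylmagnesium chloride CC(C)[Mg]Cl
Why: Iron-catalysed Kumada-type cross-coupling of an alkenyl triflate with a secondary alkyl Grignard reagent, fast enough at −30 °C to leave the allylic ether bridge untouched and free of isopropyl-to-propyl isomerisation.

Step 8
Reactants: 16 4-isopropyl-Δ3 alkene
Product: 18 6α,10α-epoxy-5βH-dauc-8-en-4β-ol (4α-isopropyl), via tertiary hydroperoxide 17 (not isolated)
Conditions: Mn(dpm)3 (10 mol %), PhSiH3, O2 (1 atm), iPrOH/CH2Cl2, 0 °C; then PPh3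
Reagents that add atoms: dioxygen O=O
Why: Mukaiyama-type hydration by metal-hydride hydrogen-atom transfer: H adds to C3 and the tertiary C4 radical is trapped by O2 on the β face, opposite the C5–C6 bond that carries the oxabicycle, giving 4β-OH/4α-iPr; the cyclopentene should react before the bridged C8=C9 alkene, which is more shielded and deactivated by its allylic C–O bond.

Step 9
Reactants: 18 bridged ether alcohol; 19 4-methoxybenzoyl chloride
Product: 22 (3R,3aR,4S,8S,8aS)-8-(acetyloxy)-3-hydroxy-6,8a-dimethyl-3-(propan-2-yl)-1,2,3,3a,4,5,8,8a-octahydroazulen-4-yl 4-methoxybenzoate, via silyl ether 20 (not isolated), via silylated diester 21 (not isolated)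
Conditions: BSA, MeCN, 60 °C, evaporate; [4-MeOC6H4CO]SbF6 (from 19 + AgSbF6, CH2Cl2, −40 °C, filtered), 2,6-di-tert-butyl-4-methylpyridine, CH2Cl2, −78 °C, 5 min; Bu4NOAc, −78 → −40 °C; citric acid, MeOH, 0 °C
Reagents that add atoms: tetrabutylammonium acetate CC(=O)[O-].CCCC[N+](CCCC)(CCCC)CCCC
Why: Proposed new method: an acylium-triggered mixed bis-acyloxylative opening of a bridging allylic ether, in which the weakly electrophilic 4-methoxybenzoylium ion acylates the ether oxygen (the only basic site once the C4 hydroxyl is masked as its silyl ether), the allylic C10–O bond of the oxonium ion ionises with participation of the new anisoyl carbonyl (a p-anisyl-stabilised seven-membered dioxacarbenium ion or its tight allyl-cation equivalent that keeps the α face of C10 covered), and acetate then attacks C10 from the β face so that the C10–OAc centre is set by inversion, C8=C9 is kept and O6 ends as the anisate; the closest known chemistry is the acylative cleavage of cyclic and oxa-bridged ethers by acyl halide/Lewis acid or anhydride/Lewis acid pairs (giving halo esters or symmetrical diesters) and the Prévost-type anti opening of acyloxonium ions by carboxylates.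

**Compound list**
1 | ethyl acetate | CCOC(C)=O | starting material
2 | but-3-en-2-one | CC(=O)C=C | starting material
3 | lithium alkoxide of ethyl 3-hydroxy-3-methylpent-4-enoate (racemic) | CCOC(=O)CC(C)(O[Li])C=C | intermediate
4 | ethyl 3-methyl-3-(trimethylsilyloxy)pent-4-enoate (racemic) | CCOC(=O)CC(C)(O[Si](C)(C)C)C=C | intermediate
5 | 3-methyl-3-(trimethylsilyloxy)pent-4-enal (racemic) | O=CCC(C)(O[Si](C)(C)C)C=C | intermediate
6 | 3-ethoxycyclopent-2-en-1-one | CCOC1=CC(=O)CC1 | starting material
7 | bromomagnesium alkoxide of 3-ethoxy-1-ethenylcyclopent-2-en-1-ol (racemic) | CCOC1=CC(O[Mg]Br)(C=C)CC1 | intermediate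
8 | 3-ethenylcyclopent-2-en-1-one | C=CC1=CC(=O)CC1 | intermediate
9 | bromomagnesium enolate of (S)-3-ethenyl-3-methylcyclopentanone (enolate C=C toward the quaternary carbon) | Br[Mg]OC1=C[C@@](C)(C=C)CC1 | intermediate
10 | tri(propan-2-yloxy)titanium enolate of (S)-3-ethenyl-3-methylcyclopentanone | CC(C)O[Ti](OC(C)C)(OC(C)C)OC1=C[C@@](C)(C=C)CC1 | intermediate
11 | (2R,3R)-3-ethenyl-2-[(1S)-1-hydroxy-3-methyl-3-(trimethylsilyloxy)pent-4-en-1-yl]-3-methylcyclopentan-1-one (both C3′ epimers) | O[C@H]([C@@H]1C(=O)CC[C@]1(C)C=C)CC(C)(O[Si](C)(C)C)C=C | intermediate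
12 | (2R,3R)-3-ethenyl-2-[(1S)-1,3-dihydroxy-3-methylpent-4-en-1-yl]-3-methylcyclopentan-1-one (both C3′ epimers) | O[C@H]([C@@H]1C(=O)CC[C@]1(C)C=C)CC(C)(O)C=C | intermediate
13 | (3aR,4S,8aR)-4,6-dihydroxy-6,8a-dimethyl-1,2,3a,4,5,6-hexahydroazulen-3(8aH)-one (cis-fused; both C6 epimers; daucane: 4-oxo, 6α-OH, 8-OH, C9=C10) | O[C@H]1CC(C)(O)C=C[C@@]2(C)CCC(=O)[C@@H]12 | intermediate
14 | bridged ether ketone: cis-fused hydroazulen-4-one with an oxygen bridge C6–O–C10 on the α face, C8=C9, 8-CH3, 1β-CH3, 5β-H | O1[C@H]2CC(C)=C[C@@H]1[C@@]3(C)CCC(=O)[C@@H]23 | intermediate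
15 | enol triflate of 14 (C3=C4–OSO2CF3) | O1[C@H]2CC(C)=C[C@@H]1[C@@]3(C)CC=C(OS(=O)(=O)C(F)(F)F)[C@@H]23 | intermediate
16 | 6α,10α-epoxy-5βH-dauca-3,8-diene (C3=C4–iPr) | O1[C@H]2CC(C)=C[C@@H]1[C@@]3(C)CC=C(C(C)C)[C@@H]23 | intermediate
17 | 6α,10α-epoxy-5βH-dauc-8-en-4β-yl hydroperoxide | O1[C@H]2CC(C)=C[C@@H]1[C@@]3(C)CC[C@@](OO)(C(C)C)[C@@H]23 | intermediate
18 | 6α,10α-epoxy-5βH-dauc-8-en-4β-ol (4α-isopropyl) | O1[C@H]2CC(C)=C[C@@H]1[C@@]3(C)CC[C@@](O)(C(C)C)[C@@H]23 | intermediate
19 | 4-methoxybenzoyl chloride | COc1ccc(cc1)C(Cl)=O | starting material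
20 | trimethylsilyl ether of 18 (4β-OSiMe3) | O1[C@H]2CC(C)=C[C@@H]1[C@@]3(C)CC[C@@](O[Si](C)(C)C)(C(C)C)[C@@H]23 | intermediate
21 | 4-O-trimethylsilyl ether of 22 | COc1ccc(C(=O)O[C@H]2CC(C)=C[C@H](OC(C)=O)[C@@]3(C)CC[C@@](O[Si](C)(C)C)(C(C)C)[C@@H]23)cc1 | intermediate
22 | (3R,3aR,4S,8S,8aS)-8-(acetyloxy)-3-hydroxy-6,8a-dimethyl-3-(propan-2-yl)-1,2,3,3a,4,5,8,8a-octahydroazulen-4-yl 4-methoxybenzoate (CNP0256979.4) | COc1ccc(C(=O)O[C@H]2CC(C)=C[C@H](OC(C)=O)[C@@]3(C)CC[C@@](O)(C(C)C)[C@@H]23)cc1 | target

**Step count**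
Total: 9 steps. Longest linear sequence: 8 steps (1, 2, 4, 5, 6, 7, 8, 9 from ethyl acetate); 7 steps from 6.

**Three steps most likely to fail**

Step 4 (three-component conjugate addition/aldol). The weak point is the face selection at C5: methyl and vinyl on C1 differ little in size, so the wanted diastereomer may be only about half of the aldol mixture. The fallback sets out from 6 and returns at 12, using an ethynyl group, which is far smaller than methyl, in place of vinyl. Compound 6 is treated with LiC≡CSiMe3 (THF, −78 °C; aqueous HCl) to give 3-[(trimethylsilyl)ethynyl]cyclopent-2-en-1-one F1. The same Cu(OTf)2/carbene-catalysed MeMgBr 1,4-addition, ClTi(OiPr)3 transmetalation, addition of 5 and citric acid/MeOH work-up give the silylalkynyl aldol F2, now attacked cleanly anti to the methyl. Bu4NF/AcOH removes the C-silyl group to give the terminal alkyne F3. Semihydrogenation (H2, Pd/CaCO3 poisoned with Pb(OAc)2, quinoline) gives 12.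

Step 8 (hydration). Hydrogen-atom transfer may not discriminate well enough between the cyclopentene and the bridged C8=C9 alkene. The fallback sets out from 16 and returns at 18 by an electrophilic, then hydridic, sequence. mCPBA/NaHCO3 (CH2Cl2, −20 °C) epoxidises the more electron-rich cyclopentene from the β face to give the 3β,4β-epoxide F4; the bridged alkene is deactivated by its allylic oxygen. LiEt3BH (THF, 0 °C) opens F4 at the secondary C3 and leaves the 4β-alcohol 18.

Step 9 (new mixed acyloxylative bridge opening). Possible failures are acyl scrambling, attack of acetate at C8, or loss of stereocontrol at C10. The fallback uses known chemistry, sets out from 20 and returns at 21. Acylative ether cleavage with 19 and catalytic ZnCl2 (CH2Cl2, 0 °C) gives the O6-anisoyl allylic chloride F5. Silver-assisted substitution (AgOAc, AcOH/CH2Cl2) then puts acetate on C10 from the face away from the C6 ester to give 21. The usual citric acid/MeOH work-up releases 22; any C10 epimer is separated.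

Further compounds
F1 | step 4 | 3-[(trimethylsilyl)ethynyl]cyclopent-2-en-1-one | C[Si](C)(C)C#CC1=CC(=O)CC1
F2 | step 4 | (2R,3S)-2-[(1S)-1,3-dihydroxy-3-methylpent-4-en-1-yl]-3-methyl-3-[(trimethylsilyl)ethynyl]cyclopentan-1-one (both C3′ epimers) | O[C@H]([C@@H]1C(=O)CC[C@]1(C)C#C[Si](C)(C)C)CC(C)(O)C=C
F3 | step 4 | (2R,3S)-2-[(1S)-1,3-dihydroxy-3-methylpent-4-en-1-yl]-3-ethynyl-3-methylcyclopentan-1-one (both C3′ epimers) | O[C@H]([C@@H]1C(=O)CC[C@]1(C)C#C)CC(C)(O)C=C
F4 | step 8 | 3β,4β:6α,10α-diepoxy-5βH-dauc-8-ene | O1[C@H]2CC(C)=C[C@@H]1[C@@]3(C)C[C@@H]4O[C@]4(C(C)C)[C@@H]23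
F5 | step 9 | 10-chloro-4β-(trimethylsilyloxy)-5βH-dauc-8-en-6α-yl 4-methoxybenzoate (C10 epimers) | COc1ccc(C(=O)O[C@H]2CC(C)=CC(Cl)[C@@]3(C)CC[C@@](O[Si](C)(C)C)(C(C)C)[C@@H]23)cc1
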